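The cyclohexene core has cis oxygens at C3 and C6 that flank the C1=C2 alkene and lie trans to the cis C4/C5 oxygens. This 1,4-dioxygenated ene pattern is traced back to dioxygen: the C3–O and C6–O bonds are disconnected to a C6=C1–C2=C3 cyclohexadiene. In one operation, singlet oxygen closes a 2,3-dioxabicyclo[2.2.2]octene across C3/C6, moves the alkene to C1=C2 and sets both new stereocentres anti to the existing diol. The precursor is the shikimic-acid-derived diene carrying the C4/C5 cis-diol as an acetonide (sole source of chirality and facial shield) with the C7 benzoate already in place. O–O reduction, deketalisation and an orthoester-mediated C5 benzoylation finish the synthesis.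

Key step: step 6

Remark on numbering and configuration: target positions are used throughout (C1 carries C7H2OBz, C2 is the alkene CH, C3–C6 are the oxygenated carbons). Shikimate C3, C4, C5, C6 and C2 become target C5, C4, C3, C2 and C6. Natural (3R,4S,5R)-shikimic acid therefore delivers C4 and C5 in the required absolute configuration, and no structure needed correction.

Step 1
Reactants: 1 shikimic acid; 2 methanol; 3 2,2-dimethoxypropane
Product: 5 methyl 3,4-O-isopropylideneshikimate, via methyl shikimate 4 (not isolated)
Conditions: CSA (cat.), MeOH, reflux; concentrate; then 2,2-dimethoxypropane, acetone, rt (same flask)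
Reagents that add atoms: methanol, CO; 2,2-dimethoxypropane, COC(C)(C)OC
Why: Fischer esterification followed by acid-catalysed transketalisation; only the cis C3/C4 diol (shikimate numbering) can close an unstrained dioxolane, so the C5 hydroxyl stays free and no stereocentre is touched.

Step 2
Reactants: 5 methyl 3,4-O-isopropylideneshikimate; 6 trifluoromethanesulfonic anhydride
Product: 7 methyl 3,4-O-isopropylidene-5-O-(trifluoromethylsulfonyl)shikimate
Conditions: Tf2O, pyridine, CH2Cl2, −20 °C (crude product used at once)
Reagents that add atoms: trifluoromethanesulfonic anhydride, O=S(=O)(OS(=O)(=O)C(F)(F)F)C(F)(F)F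
Why: O-sulfonylation of the only free (secondary) hydroxyl; the C5–O bond is not broken, so configuration is retained.

Step 3
Reactants: 7 methyl 3,4-O-isopropylidene-5-O-(trifluoromethylsulfonyl)shikimate
Product: 8 methyl (3aR,7aS)-2,2-dimethyl-3a,7a-dihydro-1,3-benzodioxole-5-carboxylate (diene ester)
Conditions: CsOAc, DMF, rt
Reagents that add atoms: none
Why: E2 elimination (E1cB-like) in which acetate removes an acidic C6 hydrogen (allylic and γ to the enoate) anti to the triflate, while H-4 is cis to the leaving group and cannot take part, so only the conjugated C5=C6 alkene should form and the ketal stereocentres stay intact.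

Step 4
Reactants: 8 diene ester
Product: 9 [(3aR,7aS)-2,2-dimethyl-3a,7a-dihydro-1,3-benzodioxol-5-yl]methanol
Conditions: DIBAL-H (2.5 equiv), CH2Cl2, −78 °C; aq. Rochelle salt work-up
Reagents that add atoms: none
Why: 1,2-hydride reduction of the dienoate to the primary allylic alcohol at low temperature leaves diene and ketal untouched, and the non-acidic work-up avoids aromatisation of the dihydrodiol ketal.

Step 5
Reactants: 9 dienyl alcohol; 10 benzoyl chloride
Product: 11 [(3aR,7aS)-2,2-dimethyl-3a,7a-dihydro-1,3-benzodioxol-5-yl]methyl benzoate (diene with target C4/C5 as cis-acetonide and the C7 benzoate)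
Conditions: BzCl, Et3N, DMAP (cat.), CH2Cl2, 0 °C; product kept cold and used promptly
Reagents that add atoms: benzoyl chloride, O=C(Cl)c1ccccc1
Why: DMAP-catalysed nucleophilic acyl substitution on the only hydroxyl group, under basic conditions that the acid-sensitive diene ketal tolerates.

Step 6
Reactants: 11 diene benzoate; 12 dioxygen
Product: 13 endoperoxide (O–O bridge from C3 to C6 on the face opposite the 4,5-acetonide; 2,3-dioxabicyclo[2.2.2]oct-5-ene with C1=C2 alkene and C7 benzoate)
Conditions: O2, TPP (cat.), visible light, CH2Cl2, −30 °C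
Reagents that add atoms: dioxygen, O=O
Why: Sensitised energy transfer from TPP generates singlet oxygen, which adds suprafacially in a concerted, asynchronous [4+2] cycloaddition to the ring-locked s-cis diene C6=C1–C2=C3, forming the C3–O and C6–O bonds and shifting the π bond to C1=C2. The closest known reaction type is the hetero-Diels–Alder photooxygenation of ketal-protected cis-5,6-dioxygenated cyclohexa-1,3-dienes, which on peroxide reduction gives conduritol-type ene-diols. The 1,2-dioxine ring of the bicycle closes by cycloaddition, both C–O bonds arising in the same pericyclic event across C3 and C6. The two new stereocentres C3 and C6 are set together: their mutual cis relationship follows from suprafacial addition, and their absolute sense is dictated by the shikimate-derived C4/C5 ketal (substrate control). The step needs π-facial selectivity, which the cis-fused dioxolane should secure because its pseudoaxial C–O bond and endo methyl group cover one face, so oxygen approaches anti. It also needs cycloaddition to win over ene reaction at the C7 methylene or the C4/C5 methine hydrogens, which the far higher [4+2] reactivity of a planar cyclic diene should secure, while the low temperature holds back endoperoxide rearrangement and diene dimerisation.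

Step 7
Reactants: 13 endoperoxide
Product: 14 cis-3,6-diol 4,5-acetonide C7 benzoate
Conditions: thiourea (2 equiv), MeOH, 0 °C to rt
Reagents that add atoms: none
Why: Reductive cleavage of the peroxide by nucleophilic attack of thiourea sulfur on oxygen breaks only the O–O bond, so both C–O bonds and the C3/C6 configurations are retained while alkene, benzoate and ketal are inert under these neutral conditions.

Step 8
Reactants: 14 cis-3,6-diol 4,5-acetonide; 15 water
Product: 16 [(3R,4S,5R,6S)-3,4,5,6-tetrahydroxycyclohex-1-en-1-yl]methyl benzoate (tetraol)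
Conditions: AcOH/H2O 4:1, 50 °C
Reagents that add atoms: none
Why: Acid-catalysed acetal hydrolysis cleaves only the ketal C–O bonds, so C4 and C5 keep their configuration, and the primary benzoate is stable to warm aqueous acetic acid.

Step 9
Reactants: 16 tetraol; 17 trimethyl orthobenzoate; 15 water
Product: 19 [(3R,4S,5R,6S)-5-(benzoyloxy)-3,4,6-trihydroxycyclohex-1-en-1-yl]methyl benzoate (target), via cyclic 4,5-orthobenzoate 18 (not isolated)
Conditions: PhC(OMe)3 (1.2 equiv), CSA (cat.), MeCN, rt; then AcOH/H2O 4:1, rt
Reagents that add atoms: trimethyl orthobenzoate, COC(OC)(OC)c1ccccc1; water, O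
Why: Acid-catalysed orthoester exchange followed by hydrolytic opening, in which only the cis C4/C5 diol can form a cis-fused five-membered orthoester; the C6 hydroxyl should sit pseudoaxial to avoid A(1,2) strain with the C1 substituent, which places C5–O axial and C4–O equatorial, so the hemiorthoester should collapse by the axial-ester rule to the C5 benzoate without touching any stereocentre.

Compound list
1 | shikimic acid, (3R,4S,5R)-3,4,5-trihydroxycyclohex-1-ene-1-carboxylic acid | OC(=O)C1=C[C@@H](O)[C@@H](O)[C@H](O)C1 | starting material
2 | methanol | CO | starting material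
3 | 2,2-dimethoxypropane | COC(C)(C)OC | starting material
4 | methyl shikimate, methyl (3R,4S,5R)-3,4,5-trihydroxycyclohex-1-ene-1-carboxylate | COC(=O)C1=C[C@@H](O)[C@@H](O)[C@H](O)C1 | intermediate
5 | methyl 3,4-O-isopropylideneshikimate, methyl (3aR,7R,7aS)-7-hydroxy-2,2-dimethyl-3a,6,7,7a-tetrahydro-1,3-benzodioxole-5-carboxylate | COC(=O)C1=C[C@H]2OC(C)(C)O[C@H]2[C@H](O)C1 | intermediate
6 | trifluoromethanesulfonic anhydride | O=S(=O)(OS(=O)(=O)C(F)(F)F)C(F)(F)F | starting material
7 | methyl 3,4-O-isopropylidene-5-O-(trifluoromethylsulfonyl)shikimate (triflate trans to the ketal oxygens) | COC(=O)C1=C[C@H]2OC(C)(C)O[C@H]2[C@H](OS(=O)(=O)C(F)(F)F)C1 | intermediate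
8 | methyl (3aR,7aS)-2,2-dimethyl-3a,7a-dihydro-1,3-benzodioxole-5-carboxylate | COC(=O)C1=C[C@H]2OC(C)(C)O[C@H]2C=C1 | intermediate
9 | [(3aR,7aS)-2,2-dimethyl-3a,7a-dihydro-1,3-benzodioxol-5-yl]methanol | OCC1=C[C@H]2OC(C)(C)O[C@H]2C=C1 | intermediate
10 | benzoyl chloride | O=C(Cl)c1ccccc1 | starting material
11 | [(3aR,7aS)-2,2-dimethyl-3a,7a-dihydro-1,3-benzodioxol-5-yl]methyl benzoate | O=C(OCC1=C[C@H]2OC(C)(C)O[C@H]2C=C1)c1ccccc1 | intermediate
12 | dioxygen | O=O | starting material
13 | endoperoxide: peroxide bridge C3–O–O–C6 anti to the cis 4,5-acetonide, C1=C2 alkene, C7 benzoate | O=C(OCC1=C[C@@H]2[C@@H]3OC(C)(C)O[C@@H]3[C@H]1OO2)c1ccccc1 | intermediate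
14 | cis-3,6-diol 4,5-acetonide C7 benzoate (both hydroxyls trans to the neighbouring ketal oxygens) | O=C(OCC1=C[C@@H](O)[C@@H]2OC(C)(C)O[C@@H]2[C@H]1O)c1ccccc1 | intermediate
15 | water | O | starting material
16 | [(3R,4S,5R,6S)-3,4,5,6-tetrahydroxycyclohex-1-en-1-yl]methyl benzoate | O=C(OCC1=C[C@@H](O)[C@H](O)[C@H](O)[C@H]1O)c1ccccc1 | intermediate
17 | trimethyl orthobenzoate | COC(OC)(OC)c1ccccc1 | starting material
18 | cyclic 4,5-O-(α-methoxybenzylidene) orthobenzoate of 16 (either epimer at the orthoester carbon) | O=C(OCC1=C[C@@H](O)[C@@H]2OC(OC)(c3ccccc3)O[C@@H]2[C@H]1O)c1ccccc1 | intermediate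
19 | [(3R,4S,5R,6S)-5-(benzoyloxy)-3,4,6-trihydroxycyclohex-1-en-1-yl]methyl benzoate | O=C(OCC1=C[C@@H](O)[C@H](O)[C@H](OC(=O)c2ccccc2)[C@H]1O)c1ccccc1 | target

Total step count: 9. Longest linear sequence: 9 steps (fully linear from shikimic acid).

Steps most likely to fail

Step 6. The diene benzoate 11 is a heat- and acid-sensitive dihydrodiol ketal. It may dimerise by Diels–Alder reaction or aromatise before it meets singlet oxygen, and ene attack at the C7 methylene may compete with cycloaddition. The fallback moves the cycloaddition one stage earlier, onto the robust diene ester 8. Sensitised photooxygenation of 8 (longer irradiation for the less electron-rich diene) should give the endoperoxide methyl ester F1, again anti to the ketal. Thiourea in methanol should reduce it to the cis-3,6-diol methyl ester F2. DIBAL-H should then give the acetonide triol F3. Benzoylation of its primary allylic hydroxyl alone (BzCl 1 equiv, 2,4,6-collidine, CH2Cl2, −40 °C) rejoins the route at 14.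

Step 9. Regiochemical leakage is possible. The orthoester may also engage the C3 or C6 hydroxyl, the hemiorthoester may open partly toward C4, and the benzoate may migrate between the cis C4/C5 oxygens. The fallback sets out from 14 and masks both allylic hydroxyls first. TIPSOTf and 2,6-lutidine should give the 3,6-bis(triisopropylsilyl) ether acetonide F4. Aqueous acetic acid should release the 3,6-bis(silyl) 4,5-diol F5. With only the cis-diol free, and the bulky C6 silyl ether forced pseudoaxial next to the C1 substituent (C5–O locked axial), PhC(OMe)3/CSA should give the bis(silyl) cyclic orthobenzoate F6. Mild aqueous acid should open it to the bis(silyl) C5 benzoate F7. HF·pyridine in THF (acidic, so no acyl migration is expected) then returns to the route at 19.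

Step 3. Substitution by acetate at C5, or decomposition of the labile triflate, may compete with elimination. The fallback sets out from 7 and makes the alkene by a syn-elimination instead. Sodium phenylselenide (PhSeSePh, NaBH4, EtOH) should displace the triflate with inversion to give the C5-epi phenyl selenide F8. H2O2 with pyridine in CH2Cl2 at 0 °C should oxidise it to the selenoxide F9. The selenoxide can only eliminate toward C6, because H-4 is anti to selenium, which returns to the route at 8.

Further compounds
F1 | step 6 | endoperoxide methyl ester (peroxide bridge C3–C6 anti to the 4,5-acetonide) | COC(=O)C1=C[C@@H]2[C@@H]3OC(C)(C)O[C@@H]3[C@H]1OO2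
F2 | step 6 | cis-3,6-diol 4,5-acetonide methyl ester | COC(=O)C1=C[C@@H](O)[C@@H]2OC(C)(C)O[C@@H]2[C@H]1O
F3 | step 6 | acetonide triol (C7 and cis-3,6 hydroxyls free) | OCC1=C[C@@H](O)[C@@H]2OC(C)(C)O[C@@H]2[C@H]1O
F4 | step 9 | 3,6-bis(triisopropylsilyl) ether of 14 | O=C(OCC1=C[C@@H](O[Si](C(C)C)(C(C)C)C(C)C)[C@@H]2OC(C)(C)O[C@@H]2[C@H]1O[Si](C(C)C)(C(C)C)C(C)C)c1ccccc1
F5 | step 9 | 3,6-bis(triisopropylsilyl) 4,5-diol C7 benzoate | O=C(OCC1=C[C@@H](O[Si](C(C)C)(C(C)C)C(C)C)[C@H](O)[C@H](O)[C@H]1O[Si](C(C)C)(C(C)C)C(C)C)c1ccccc1
F6 | step 9 | 3,6-bis(triisopropylsilyl) cyclic 4,5-orthobenzoate (either epimer at the orthoester carbon) | O=C(OCC1=C[C@@H](O[Si](C(C)C)(C(C)C)C(C)C)[C@@H]2OC(OC)(c3ccccc3)O[C@@H]2[C@H]1O[Si](C(C)C)(C(C)C)C(C)C)c1ccccc1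
F7 | step 9 | 3,6-bis(triisopropylsilyl) C5,C7-dibenzoate | O=C(OCC1=C[C@@H](O[Si](C(C)C)(C(C)C)C(C)C)[C@H](O)[C@H](OC(=O)c2ccccc2)[C@H]1O[Si](C(C)C)(C(C)C)C(C)C)c1ccccc1
F8 | step 3 | methyl 5-epi-5-deoxy-5-(phenylselanyl)-3,4-O-isopropylideneshikimate | COC(=O)C1=C[C@H]2OC(C)(C)O[C@H]2[C@@H]([Se]c3ccccc3)C1
F9 | step 3 | selenoxide of F8 | COC(=O)C1=C[C@H]2OC(C)(C)O[C@H]2[C@@H]([Se](=O)c3ccccc3)C1
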